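With the seven-membered ring numbered C1 (ketone), C2 (CH2OH-bearing), C3, C4, C5 (quaternary), C6 and C7, the plan reads C6, C7 and their two cis arms (C6–CH=CH–O and C7–CH2–CO–CH3) as the six ring carbons and the methyl group of a para-tolyl ring bound to C5. Everything rests on the C1–C7 disconnection. One intramolecular Friedel–Crafts acylation closes the cycloheptanone onto the tolyl position ortho to C5. Its precursor is an enantiopure 5-methyl-5-(4-methylphenyl)octanoic acid whose other three-carbon arm ends in a pivalate. Birch reduction, cleavage of the methyl-bearing alkene and a hydrogenation steered by a temporary C1 carbinol later unmask the arene.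

Key step: step 8

Locants: the target numbering C1–C7 is kept for all intermediates. The other four tolyl carbons are Ca (next to C7, future acetonyl CH2), Cb (methyl-bearing, future ketone carbon), Cc (future O–CH=) and Cd (next to C6, future =CH).

Assumption: step 11 is drawn for osmylation on the ring face that carries the C5 methyl group. The other cis-diol would be carried along, because Cb and Cc lose their stereochemistry in step 20.

Step 1
Reactants: 1 3-methylcyclohex-2-en-1-one; 2 4-methylphenylboronic acid
Product: 3 (S)-3-methyl-3-(4-methylphenyl)cyclohexan-1-one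
Conditions: Pd(OCOCF3)2 (5 mol %), (R)-t-BuPyOx (6 mol %), NH4PF6, H2O, ClCH2CH2Cl, 40 °C
Reagents that add atoms: none
Why: Enantioselective palladium-catalysed 1,4-addition of an arylboronic acid to a β-substituted cyclic enone, in which the pyridine-oxazoline ligand selects the enone face; the S ligand gives R ketones in this series, so the R ligand should set the quaternary carbon (future C5) as S.

Step 2
Reactants: 3 (S)-3-methyl-3-(4-methylphenyl)cyclohexan-1-one
Product: 5 (S)-trimethyl{[5-methyl-5-(4-methylphenyl)cyclohex-1-en-1-yl]oxy}silane, via lithium enolate 4 (not isolated)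
Conditions: LiN(i-Pr)2, THF, −78 °C; Me3SiCl, −78 °C → 0 °C
Reagents that add atoms: chlorotrimethylsilane, C[Si](C)(C)Cl
Why: Kinetic silyl enol ether formation, because the hindered amide removes a proton from the α-CH2 remote from the quaternary carbon rather than from the neopentyl-type α-CH2, and O-silylation fixes that regiochemistry.

Step 3
Reactants: 5 (S)-trimethyl{[5-methyl-5-(4-methylphenyl)cyclohex-1-en-1-yl]oxy}silane
Product: 7 (3S)-6-hydroxy-3-methyl-3-(4-methylphenyl)hexanoic acid, via methoxy hydroperoxide 6 (not isolated)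
Conditions: O3 (1 equiv, dye end point), CH2Cl2/MeOH, −78 °C; NaBH4, −78 °C → rt; aq. citric acid
Reagents that add atoms: ozone, [O-][O+]=O
Why: Ozonolysis of a silyl enol ether, whose electron-rich C=C reacts far faster than the tolyl ring; the silyloxy carbon emerges as the acid and the other carbon as a peroxy acetal that NaBH4 reduces to the primary alcohol, so the two arms leave the flask differentiated.

Step 4
Reactants: 7 (3S)-6-hydroxy-3-methyl-3-(4-methylphenyl)hexanoic acid
Product: 9 (3S)-3-methyl-3-(4-methylphenyl)-6-(pivaloyloxy)hexanoic acid, via mixed anhydride 8 (not isolated)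
Conditions: t-BuCOCl (2.2 equiv), pyridine, 0 °C → rt; H2O
Reagents that add atoms: pivaloyl chloride, CC(C)(C)C(=O)Cl; water, O
Why: O-acylation of the primary alcohol with an acid chloride, in which the carboxyl group is only tied up for a time as the mixed anhydride that water and pyridine hydrolyse again at its less hindered carbonyl.

Step 5
Reactants: 9 (3S)-3-methyl-3-(4-methylphenyl)-6-(pivaloyloxy)hexanoic acid
Product: 10 (4S)-6-hydroxy-4-methyl-4-(4-methylphenyl)hexyl pivalate
Conditions: BH3·THF, THF, 0 °C → rt; MeOH
Reagents that add atoms: none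
Why: Chemoselective borane reduction, since a free carboxylic acid is reduced through its acyloxyborane much faster than a hindered ester, so the pivalate should survive.

Step 6
Reactants: 10 (4S)-6-hydroxy-4-methyl-4-(4-methylphenyl)hexyl pivalate; 11 benzyl (triphenylphosphoranylidene)acetate
Product: 13 benzyl (2E,5S)-5-methyl-5-(4-methylphenyl)-8-(pivaloyloxy)oct-2-enoate, via aldehyde 12 (not isolated)
Conditions: TEMPO (10 mol %), PhI(OAc)2, CH2Cl2, rt; then 11 (2.5 equiv), rt
Reagents that add atoms: none
Why: One-pot oxoammonium oxidation and Wittig olefination, in which the oxidation stops at the aldehyde and the stabilised ylide adds the future C2 and C1 as an E enoate.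

Step 7
Reactants: 13 benzyl (2E,5S)-5-methyl-5-(4-methylphenyl)-8-(pivaloyloxy)oct-2-enoate
Product: 14 (5R)-5-methyl-5-(4-methylphenyl)-8-(pivaloyloxy)octanoic acid
Conditions: H2 (1 atm), Pd/C, EtOAc, rt
Reagents that add atoms: none
Why: Catalytic hydrogenation saturates the enoate and hydrogenolyses the benzyl ester in the same operation, so the free acid is reached without a basic hydrolysis that could touch the pivalate (the descriptor changes only because the ranking of the two arms changes).

Step 8
Reactants: 14 (5R)-5-methyl-5-(4-methylphenyl)-8-(pivaloyloxy)octanoic acid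
Product: 16 (9R)-3,9-dimethyl-9-[3-(pivaloyloxy)propyl]-6,7,8,9-tetrahydro-5H-benzo[7]annulen-5-one, via acid chloride 15 (not isolated)
Conditions: (COCl)2, DMF (cat.), CH2Cl2, rt; then AlCl3 (3 equiv), CH2Cl2 (dilute), 0 °C
Reagents that add atoms: none
Why: Oxalyl chloride turns the acid into its chloride, AlCl3 ionises this to the acylium ion, and the tolyl carbon ortho to the C5-bearing ipso carbon attacks it to give an arenium ion that loses a proton, forming C1–C7 (intramolecular Friedel–Crafts acylation, the classical way from 5-arylpentanoic acids to benzosuberones, also with a quaternary benzylic carbon). The seven-membered ring closes by ortho annulation, formally 7-endo-trig at the C6=C7 arene bond and exo at the acylium carbon, and the geminal substitution at C5 helps the chain to fold. No stereocentre is created, and C5, which carries no hydrogen and is not ionised at 0 °C, should keep its configuration. The regioselectivity that is needed is built in: the two ortho positions are equivalent by rotation of the ring, the para position carries the methyl group, and ipso attack is reversible. Chemoselectivity rests on the primary pivalate, which only binds an extra equivalent of AlCl3, and on the deactivated aryl ketone product, which is not acylated again.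

Step 9
Reactants: 16 (9R)-3,9-dimethyl-9-[3-(pivaloyloxy)propyl]-6,7,8,9-tetrahydro-5H-benzo[7]annulen-5-one
Product: 17 (5R,9R)-3,9-dimethyl-9-[3-(pivaloyloxy)propyl]-6,7,8,9-tetrahydro-5H-benzo[7]annulen-5-ol (C1 hydroxyl cis to the C5 chain)
Conditions: (S)-Me-CBS (15 mol %), BH3·SMe2, THF, −20 °C; MeOH
Reagents that add atoms: none
Why: Corey–Bakshi–Shibata reduction of an aryl alkyl ketone, in which the S catalyst (aryl as the large group) should give the R carbinol and so place the C1 hydroxyl on the ring face of the C5 chain, while any minor C5 enantiomer becomes a separable diastereomer.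

Step 10
Reactants: 17 (5R,9R)-3,9-dimethyl-9-[3-(pivaloyloxy)propyl]-6,7,8,9-tetrahydro-5H-benzo[7]annulen-5-ol
Product: 19 (5R,9R)-9-(3-hydroxypropyl)-3,9-dimethyl-1,4,6,7,8,9-hexahydro-5H-benzo[7]annulen-5-ol (alkenes C6=C7 and Cb=Cc), via lithium alkoxide 18 (not isolated)
Conditions: n-BuLi (1.05 equiv), THF, −78 °C; Li (excess), NH3/THF, t-BuOH, −78 → −33 °C; isoprene, then NH4Cl
Reagents that add atoms: none
Why: Birch reduction of a 1,2,4-trialkylbenzene protonates the two unsubstituted, para-related carbons Ca and Cd and leaves C6=C7 and Cb=Cc; the benzylic oxygen is kept because it is present as a lithium alkoxide, which is no leaving group and stays deprotonated beside the less acidic t-BuOH, and the pivalate is cleaved reductively in the same flask.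

Step 11
Reactants: 19 (5R,9R)-9-(3-hydroxypropyl)-3,9-dimethyl-1,4,6,7,8,9-hexahydro-5H-benzo[7]annulen-5-ol
Product: 20 tetraol (19 with Cb=Cc turned into a cis-diol on the face of the C5 methyl group; C6=C7 retained)
Conditions: OsO4 (2 mol %), NMO, acetone/H2O, 0 °C
Reagents that add atoms: N-methylmorpholine N-oxide, C[N+]1([O-])CCOCC1; water, O
Why: Catalytic osmium tetroxide dihydroxylation, in which the bulky oxidant takes the trisubstituted Cb=Cc bond in preference to the tetrasubstituted C6=C7 bond flanked by quaternary C5 and the C1 carbinol, and syn addition gives a cis-diol whose two centres are only temporary.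

Step 12
Reactants: 20 tetraol
Product: 21 acetonide diol (Cb/Cc dioxolane; free allylic C1 hydroxyl and free chain hydroxyl)
Conditions: Me2C(OMe)2, PPTS (cat.), CH2Cl2, 0 °C → rt
Reagents that add atoms: 2,2-dimethoxypropane, COC(C)(C)OC
Why: Acid-catalysed transketalisation picks out the only cis-1,2-diol, which removes the two homoallylic hydroxyls as competing directing groups and masks the future keto aldehyde, while the weak acid should leave the allylic carbinol alone.

Step 13
Reactants: 21 acetonide diol
Product: 22 cis-fused saturated diol (H6 and H7 on the face of the C5 chain and the C1 hydroxyl; Ca and Cd on the face of the C5 methyl group)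
Conditions: [Ir(cod)(PCy3)(py)]PF6 (10 mol %, two portions), H2 (50 bar), CH2Cl2, rt
Reagents that add atoms: none
Why: Hydroxyl-directed homogeneous hydrogenation, in which the cationic iridium dihydride binds the allylic C1 hydroxyl (the chain hydroxyl lies on the same face) and adds H2 syn to that face of the tetrasubstituted ring-fusion alkene, setting the centres that are 6S and 7R in the target.

Step 14
Reactants: 22 cis-fused saturated diol
Product: 23 keto aldehyde (C1 ketone; chain CH2CH2CHO)
Conditions: (n-Pr4N)RuO4 (5 mol %), NMO, 4 Å MS, CH2Cl2, rt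
Reagents that add atoms: none
Why: Ley–Griffith oxidation converts the primary and the secondary alcohol together under neutral conditions, so C7 next to the new ketone should not epimerise, and the C1 centre is erased once it has done its work.

Step 15
Reactants: 23 keto aldehyde
Product: 24 (R)-isopropenyl carbinol (chain CH2CH2CH(OH)C(CH3)=CH2; C1 ketone untouched)
Conditions: [CH2=C(CH3)]2Zn (from CH2=C(CH3)MgBr, ZnCl2, Et2O; 1,4-dioxane, filtered), (−)-MIB (10 mol %), toluene, −10 °C; aq. NH4Cl
Reagents that add atoms: diisopropenylzinc, C=C(C)[Zn]C(C)=C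
Why: Amino-alcohol-catalysed addition of an alkenylzinc reagent to an aldehyde, in which the organozinc ignores the hindered ketone and (−)-MIB directs transfer to the Si face of the aldehyde, which here means the R carbinol, a centre too remote for substrate control.

Step 16
Reactants: 24 (R)-isopropenyl carbinol
Product: 25 TBS ether of 24
Conditions: TBSCl, imidazole, DMF, rt
Reagents that add atoms: tert-butyldimethylsilyl chloride, CC(C)(C)[Si](C)(C)Cl
Why: Standard silylation of a secondary allylic alcohol under weakly basic conditions that leave C7 and the acetonide alone and remove the only acidic O–H before the enolate chemistry.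

Step 17
Reactants: 25 TBS ether of 24
Product: 27 C2=C3 enone, via lithium enolate 26 (not isolated)
Conditions: LiN(i-Pr)2, THF, −78 °C; PhS(Cl)=N-t-Bu, −78 °C
Reagents that add atoms: none
Why: Mukaiyama dehydrogenation, in which kinetic deprotonation takes the C2 methylene rather than the tertiary C7–H, the enolate attacks sulfur and an intramolecular syn elimination at −78 °C gives the enone in one operation without equilibrating C7.

Step 18
Reactants: 27 C2=C3 enone
Product: 28 2-(hydroxymethyl) enone
Conditions: aq. HCHO (37 %), DMAP (0.3 equiv), THF/H2O, rt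
Reagents that add atoms: formaldehyde, C=O
Why: Morita–Baylis–Hillman reaction, in which DMAP adds reversibly to C3, the resulting enolate is hydroxymethylated at C2 and loss of DMAP restores the enone, the base being too weak to enolise C7 at a useful rate.

Step 19
Reactants: 28 2-(hydroxymethyl) enone
Product: 29 TBDPS ether of 28
Conditions: TBDPSCl, imidazole, CH2Cl2, 0 °C → rt
Reagents that add atoms: tert-butyldiphenylsilyl chloride, CC(C)(C)[Si](Cl)(c1ccccc1)c1ccccc1
Why: Silylation of the primary allylic alcohol with the most acid-stable common silyl group, chosen so that it outlasts the acetonide hydrolysis of the next step.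

Step 20
Reactants: 29 TBDPS ether of 28
Product: 31 monocyclic keto aldehyde (C7–CH2COCH3 and C6–CH2CHO cis to each other and to the C5 methyl group), via diol 30 (not isolated)
Conditions: AcOH/H2O (4:1), 45 °C; evaporate; NaIO4, THF/pH 7 buffer, 0 °C
Reagents that add atoms: none
Why: Aqueous acetic acid hydrolyses the dioxolane but not the TBDPS ether or the secondary TBS ether, and the Malaprade cleavage of the cis-diol breaks Cb–Cc at neutral pH, releasing the methyl ketone on the C7 arm and the aldehyde on the C6 arm with C6 and C7 untouched.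

Step 21
Reactants: 32 3-methylbut-2-enoic acid (senecioic acid, two molecules)
Product: 33 3-methylbut-2-enoic anhydride
Conditions: DCC (0.5 equiv), CH2Cl2, 0 °C → rt; filter
Reagents that add atoms: none
Why: Carbodiimide dehydration of two acid molecules gives the symmetrical anhydride, an acyl donor that avoids the vinylketene pathway by which the acid chloride and an amine move the double bond out of conjugation.

Step 22
Reactants: 31 monocyclic keto aldehyde; 33 3-methylbut-2-enoic anhydride
Product: 34 bis-silylated target ((E)-enol senecioate at C6)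
Conditions: 33 (3 equiv), Et3N, DMAP (0.2 equiv), CH2Cl2, rt
Reagents that add atoms: none
Why: Enol ester formation by amine-mediated O-acylation of an aldehyde enolate, in which only the aldehyde is enolised by the amine, the acylpyridinium ion traps the enolate on oxygen and the bulky C6 residue next to quaternary C5 should favour the E isomer.

Step 23
Reactants: 34 bis-silylated target
Product: 35 CNP0257974.2 (5S,6S,7R; side-chain carbinol R; E enol ester)
Conditions: HF·pyridine, pyridine/THF, 0 °C → rt
Reagents that add atoms: none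
Why: Fluoride-mediated desilylation in a mildly acidic medium removes both silyl ethers without cleaving the enol ester or enolising C7.

Compound list
1 | 3-methylcyclohex-2-en-1-one | CC1=CC(=O)CCC1 | starting material
2 | 4-methylphenylboronic acid | Cc1ccc(B(O)O)cc1 | starting material
3 | (S)-3-methyl-3-(4-methylphenyl)cyclohexan-1-one | O=C1CCC[C@](C)(c2ccc(C)cc2)C1 | intermediate
4 | lithium enolate of 3 (C=C away from the quaternary carbon) | [Li]OC1=CCC[C@](C)(c2ccc(C)cc2)C1 | intermediate
5 | (S)-trimethyl{[5-methyl-5-(4-methylphenyl)cyclohex-1-en-1-yl]oxy}silane | C[Si](C)(C)OC1=CCC[C@](C)(c2ccc(C)cc2)C1 | intermediate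
6 | trimethylsilyl (3S)-6-hydroperoxy-6-methoxy-3-methyl-3-(4-methylphenyl)hexanoate | COC(OO)CC[C@@](C)(CC(=O)O[Si](C)(C)C)c1ccc(C)cc1 | intermediate
7 | (3S)-6-hydroxy-3-methyl-3-(4-methylphenyl)hexanoic acid | OCCC[C@@](C)(CC(=O)O)c1ccc(C)cc1 | intermediate
8 | mixed pivalic anhydride of 9 | CC(C)(C)C(=O)OCCC[C@@](C)(CC(=O)OC(=O)C(C)(C)C)c1ccc(C)cc1 | intermediate
9 | (3S)-3-methyl-3-(4-methylphenyl)-6-(pivaloyloxy)hexanoic acid | CC(C)(C)C(=O)OCCC[C@@](C)(CC(=O)O)c1ccc(C)cc1 | intermediate
10 | (4S)-6-hydroxy-4-methyl-4-(4-methylphenyl)hexyl pivalate | CC(C)(C)C(=O)OCCC[C@@](C)(CCO)c1ccc(C)cc1 | intermediate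
11 | benzyl (triphenylphosphoranylidene)acetate | O=C(C=P(c1ccccc1)(c1ccccc1)c1ccccc1)OCc1ccccc1 | starting material
12 | (4S)-4-methyl-4-(4-methylphenyl)-6-oxohexyl pivalate | CC(C)(C)C(=O)OCCC[C@@](C)(CC=O)c1ccc(C)cc1 | intermediate
13 | benzyl (2E,5S)-5-methyl-5-(4-methylphenyl)-8-(pivaloyloxy)oct-2-enoate | CC(C)(C)C(=O)OCCC[C@@](C)(C/C=C/C(=O)OCc1ccccc1)c1ccc(C)cc1 | intermediate
14 | (5R)-5-methyl-5-(4-methylphenyl)-8-(pivaloyloxy)octanoic acid | CC(C)(C)C(=O)OCCC[C@@](C)(CCCC(=O)O)c1ccc(C)cc1 | intermediate
15 | (5R)-5-methyl-5-(4-methylphenyl)-8-(pivaloyloxy)octanoyl chloride | CC(C)(C)C(=O)OCCC[C@@](C)(CCCC(=O)Cl)c1ccc(C)cc1 | intermediate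
16 | (9R)-3,9-dimethyl-9-[3-(pivaloyloxy)propyl]-6,7,8,9-tetrahydro-5H-benzo[7]annulen-5-one | CC(C)(C)C(=O)OCCC[C@@]1(C)CCCC(=O)c2cc(C)ccc21 | intermediate
17 | (5R,9R)-3,9-dimethyl-9-[3-(pivaloyloxy)propyl]-6,7,8,9-tetrahydro-5H-benzo[7]annulen-5-ol | CC(C)(C)C(=O)OCCC[C@@]1(C)CCC[C@@H](O)c2cc(C)ccc21 | intermediate
18 | lithium alkoxide of 17 | CC(C)(C)C(=O)OCCC[C@@]1(C)CCC[C@@H](O[Li])c2cc(C)ccc21 | intermediate
19 | (5R,9R)-9-(3-hydroxypropyl)-3,9-dimethyl-1,4,6,7,8,9-hexahydro-5H-benzo[7]annulen-5-ol | OCCC[C@@]1(C)CCC[C@@H](O)C2=C1CC=C(C)C2 | intermediate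
20 | tetraol: 19 with a cis-diol at Cb/Cc on the face of the C5 methyl group | OCCC[C@@]1(C)CCC[C@@H](O)C2=C1C[C@@H](O)[C@@](C)(O)C2 | intermediate
21 | acetonide of 20 at Cb/Cc, C1 and chain hydroxyls free | OCCC[C@@]1(C)CCC[C@@H](O)C2=C1C[C@H]3OC(C)(C)O[C@@]3(C)C2 | intermediate
22 | cis-fused saturated diol, H6 and H7 cis to the C5 chain and the C1 hydroxyl | OCCC[C@@]1(C)CCC[C@@H](O)[C@H]2[C@@H]1C[C@H]3OC(C)(C)O[C@@]3(C)C2 | intermediate
23 | keto aldehyde: C1 ketone and chain aldehyde | O=CCC[C@@]1(C)CCCC(=O)[C@H]2[C@@H]1C[C@H]3OC(C)(C)O[C@@]3(C)C2 | intermediate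
24 | (R)-isopropenyl carbinol | C=C(C)[C@H](O)CC[C@@]1(C)CCCC(=O)[C@H]2[C@@H]1C[C@H]3OC(C)(C)O[C@@]3(C)C2 | intermediate
25 | TBS ether of 24 | C=C(C)[C@H](O[Si](C)(C)C(C)(C)C)CC[C@@]1(C)CCCC(=O)[C@H]2[C@@H]1C[C@H]3OC(C)(C)O[C@@]3(C)C2 | intermediate
26 | lithium C1=C2 enolate of 25 | C=C(C)[C@H](O[Si](C)(C)C(C)(C)C)CC[C@@]1(C)CCC=C(O[Li])[C@H]2[C@@H]1C[C@H]3OC(C)(C)O[C@@]3(C)C2 | intermediate
27 | C2=C3 enone | C=C(C)[C@H](O[Si](C)(C)C(C)(C)C)CC[C@@]1(C)CC=CC(=O)[C@H]2[C@@H]1C[C@H]3OC(C)(C)O[C@@]3(C)C2 | intermediate
28 | 2-(hydroxymethyl) enone | C=C(C)[C@H](O[Si](C)(C)C(C)(C)C)CC[C@@]1(C)CC=C(CO)C(=O)[C@H]2[C@@H]1C[C@H]3OC(C)(C)O[C@@]3(C)C2 | intermediate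
29 | TBDPS ether of 28 | C=C(C)[C@H](O[Si](C)(C)C(C)(C)C)CC[C@@]1(C)CC=C(CO[Si](c4ccccc4)(c5ccccc5)C(C)(C)C)C(=O)[C@H]2[C@@H]1C[C@H]3OC(C)(C)O[C@@]3(C)C2 | intermediate
30 | Cb/Cc cis-diol from 29 | C=C(C)[C@H](O[Si](C)(C)C(C)(C)C)CC[C@@]1(C)CC=C(CO[Si](c4ccccc4)(c5ccccc5)C(C)(C)C)C(=O)[C@H]2[C@@H]1C[C@@H](O)[C@@](C)(O)C2 | intermediate
31 | monocyclic keto aldehyde, C6 and C7 arms cis | C=C(C)[C@H](O[Si](C)(C)C(C)(C)C)CC[C@@]1(C)CC=C(CO[Si](c2ccccc2)(c2ccccc2)C(C)(C)C)C(=O)[C@H](CC(C)=O)[C@@H]1CC=O | intermediate
32 | 3-methylbut-2-enoic acid | CC(C)=CC(=O)O | starting material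
33 | 3-methylbut-2-enoic anhydride | CC(C)=CC(=O)OC(=O)C=C(C)C | intermediate
34 | bis-silylated target with the (E)-enol senecioate | C=C(C)[C@H](O[Si](C)(C)C(C)(C)C)CC[C@@]1(C)CC=C(CO[Si](c2ccccc2)(c2ccccc2)C(C)(C)C)C(=O)[C@H](CC(C)=O)[C@@H]1/C=C/OC(=O)C=C(C)C | intermediate
35 | CNP0257974.2 | C=C(C)[C@H](O)CC[C@@]1(C)CC=C(CO)C(=O)[C@H](CC(C)=O)[C@@H]1/C=C/OC(=O)C=C(C)C | target

Total step count: 23. Longest linear sequence: 22 (steps 1–20, 22 and 23; step 21 is a side branch).

The three steps most likely to fail:

Step 22. The amine may trigger an intramolecular aldol reaction between the two cis arms. It may also cause slow epimerisation at C7, incomplete E selectivity, or migration of the senecioyl double bond out of conjugation. The fallback avoids a free enolate and sets out from 31. ZnCl2-catalysed addition of 3-methylbut-2-enoyl chloride across the aldehyde C=O, in which the ketones take no part, gives the 1-chloroalkyl senecioate F1 as a mixture at the chlorine-bearing carbon. Short treatment with i-Pr2NEt in warm toluene then removes HCl by anti elimination from the conformer that keeps the ring residue and the acyloxy group apart. This comes back to the route at 34.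

Step 10. The benzylic C1 oxygen may be lost reductively if the alkoxide is protonated during the reduction or the quench, and the hindered, electron-rich arene may be reduced incompletely. The fallback gives up this oxygen on purpose and puts it back by allylic oxidation, setting out from 17.
- Li in NH3/THF with EtOH and no prior deprotonation gives the deoxygenated diene alcohol F2.
- OsO4/NMO gives the triol F3, and Me2C(OMe)2/PPTS gives the acetonide F4.
- CrO3·3,5-dimethylpyrazole in CH2Cl2 oxidises C1, the only unencumbered allylic methylene (Ca and Cd are deactivated by the neighbouring C–O bonds), together with the primary alcohol, giving the enone aldehyde F5.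
- (S)-Me-CBS with excess BH3·SMe2 reduces the aldehyde and, under catalyst control, the enone, and comes back to the route at 21.

Step 18. Addition of DMAP to the hindered seven-membered enone may be sluggish, and the long exposure to aqueous base that follows may erode C7. The fallback replaces organocatalysis by cross-coupling and sets out from 27. I2 and pyridine in CH2Cl2 give the 2-iodoenone F6. Stille coupling with (tributylstannyl)methanol (PdCl2(PhCN)2, AsPh3, CuI, NMP, 60 °C) then comes back to the route at 28.

Further compounds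
F1 | step 22 | 1-chloroalkyl senecioate of 31 (Cc carries Cl and the senecioyloxy group, both epimers) | C=C(C)[C@H](O[Si](C)(C)C(C)(C)C)CC[C@@]1(C)CC=C(CO[Si](c2ccccc2)(c2ccccc2)C(C)(C)C)C(=O)[C@H](CC(C)=O)[C@@H]1CC(Cl)OC(=O)C=C(C)C
F2 | step 10 | C1-deoxy analogue of 19 | OCCC[C@@]1(C)CCCCC2=C1CC=C(C)C2
F3 | step 10 | C1-deoxy analogue of 20 | OCCC[C@@]1(C)CCCCC2=C1C[C@@H](O)[C@@](C)(O)C2
F4 | step 10 | C1-deoxy analogue of 21 | OCCC[C@@]1(C)CCCCC2=C1C[C@H]3OC(C)(C)O[C@@]3(C)C2
F5 | step 10 | C1 enone (C6=C7 retained) with chain aldehyde and Cb/Cc acetonide | O=CCC[C@@]1(C)CCCC(=O)C2=C1C[C@H]3OC(C)(C)O[C@@]3(C)C2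
F6 | step 18 | 2-iodo analogue of 27 | C=C(C)[C@H](O[Si](C)(C)C(C)(C)C)CC[C@@]1(C)CC=C(I)C(=O)[C@H]2[C@@H]1C[C@H]3OC(C)(C)O[C@@]3(C)C2
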